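**Retrosynthetic overview**

1. Target 19 is cut at the enone C=C (Claisen–Schmidt) into the ring A methyl ketone 10 and the ring B aldehyde 15. The pyran ring of 15 comes from a propargyl aryl ether of 4-hydroxybenzaldehyde (Claisen rearrangement, then electrocyclisation).
2. The acetyl group at C5 of ring A is placed by lithiation ortho to the C4 carbamate of dihydrobenzofuran 8. The carbamate and the silyl ether are removed last.
3. The strategy rests on the dihydrofuran ring fused to ring A (O1–C2–C3–C3a–C7a). C2 carries a hydrogen next to O1 and C3 is benzylic, so the C2–C3 bond is made by insertion of a C3 carbene (the former formyl carbon of a 2,6-dioxygenated benzaldehyde) into the O–CH2 group of an aryl 2-methyl-2-silyloxypropyl ether. This closes the ring and sets the only stereocentre, C2 (R).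
4. The ether comes from 2,6-dihydroxybenzaldehyde 1 and 2,2-dimethyloxirane 2. Ring order: dihydrofuran on ring A (step 5), pyran on ring B (step 8), union of the halves (step 9).

Key step: step 5

Catalyst: [Co(P*)] is the divalent cobalt complex of the dianion of 5,15-bis(3,5-di-tert-butylphenyl)-10,20-bis{2,6-bis[(2,2-dimethylcyclopropanecarbonyl)amino]phenyl}porphyrin, a D2-symmetric chiral amidoporphyrin.

Assumption: the sense of induction of [Co(P*)] for this ether cannot be assigned beforehand. Both antipodes of P* are available from (S)- and (R)-2,2-dimethylcyclopropanecarboxamide, and the one that delivers (2R)-8 is used.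

**Route**

Step 1
Reactants: 1 2,6-dihydroxybenzaldehyde; 2 2,2-dimethyloxirane
Product: 3 2-hydroxy-6-(2-hydroxy-2-methylpropoxy)benzaldehyde
Conditions: K2CO3 (0.3 equiv), 2 (1.1 equiv), DMF, 90 °C, sealed vessel
Reagents that add atoms: none
Why: Phenoxide opening of the epoxide at its unhindered CH2 terminus (SN2) gives the aryl ether with a free tertiary alcohol, and the remaining phenol, locked in a hydrogen bond to the formyl group, reacts more slowly, so that about one equivalent of oxirane should stop at mono-alkylation.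

Step 2
Reactants: 3 2-hydroxy-6-(2-hydroxy-2-methylpropoxy)benzaldehyde
Product: 4 2-formyl-3-(2-hydroxy-2-methylpropoxy)phenyl diethylcarbamate
Conditions: Et2NCOCl, K2CO3, MeCN, reflux
Reagents that add atoms: diethylcarbamoyl chloride, CCN(CC)C(Cl)=O
Why: O-Carbamoylation of the phenoxide with the carbamoyl chloride, in which the hindered, non-ionised tertiary alcohol does not compete under carbonate conditions.

Step 3
Reactants: 4 2-formyl-3-(2-hydroxy-2-methylpropoxy)phenyl diethylcarbamate
Product: 5 2-formyl-3-[2-methyl-2-(triethylsilyloxy)propoxy]phenyl diethylcarbamate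
Conditions: Et3SiOTf, 2,6-lutidine, CH2Cl2, −78 to 0 °C
Reagents that add atoms: triethylsilyl trifluoromethanesulfonate, CC[Si](CC)(CC)OS(=O)(=O)C(F)(F)F
Why: Silylation of a tertiary alcohol with a silyl triflate and a hindered pyridine base, to which the non-enolisable aryl aldehyde and the carbamate are inert; the silyl ether removes the acidic O–H before the cobalt and organolithium steps.

Step 4
Reactants: 5 2-formyl-3-[2-methyl-2-(triethylsilyloxy)propoxy]phenyl diethylcarbamate
Product: 6 2-[(E)-(2-tosylhydrazinylidene)methyl]-3-[2-methyl-2-(triethylsilyloxy)propoxy]phenyl diethylcarbamate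
Conditions: TsNHNH2, MeOH, rt to 40 °C
Reagents that add atoms: 4-methylbenzenesulfonohydrazide (tosylhydrazide), Cc1ccc(cc1)S(=O)(=O)NN
Why: Condensation of the aldehyde with the sulfonyl hydrazide gives the (E)-N-tosylhydrazone, the Bamford–Stevens precursor of the diazo compound, under neutral conditions that leave the silyl ether and carbamate intact.

Step 5
Reactants: 6 2-[(E)-(2-tosylhydrazinylidene)methyl]-3-[2-methyl-2-(triethylsilyloxy)propoxy]phenyl diethylcarbamate
Product: 8 (2R)-2-[2-(triethylsilyloxy)propan-2-yl]-2,3-dihydro-1-benzofuran-4-yl diethylcarbamate, via aryldiazomethane 7 (not isolated)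
Conditions: [Co(P*)] (divalent cobalt, 2–5 mol %), Cs2CO3 (2 equiv), 1,4-dioxane, 40–60 °C, argon
Reagents that add atoms: none
Why: Cs2CO3 deprotonates the tosylhydrazone, whose anion loses p-toluenesulfinate (Bamford–Stevens) to give aryldiazomethane 7, and the divalent cobalt metalloradical takes 7 up with loss of dinitrogen to form a trivalent cobalt carbene radical centred on the future C3. This radical abstracts one hydrogen of the ether O–CH2 group through a six-membered transition state (1,5-hydrogen atom transfer), and the resulting oxygen-stabilised radical attacks the cobalt-bound carbon with Co–C homolysis, forming the C2–C3 bond and closing the dihydrofuran ring by 5-exo-tet radical substitution. The closest known reaction is the cobalt porphyrin metalloradical 1,5-C–H alkylation of ortho-alkoxy and ortho-amino aryldiazomethanes generated from tosylhydrazones, which gives 2-substituted 2,3-dihydrobenzofurans and indolines; here the ether methylene is activated by oxygen only and flanked by a quaternary carbon. The C2 stereocentre arises from the choice between the two enantiotopic O–CH2 hydrogens and the face of radical recombination, both governed by the chiral cavity of P* (amide N–H hydrogen bonds, cyclopropane walls), with the antipode of P* chosen to give (2R). Site selectivity is secured by the substrate, since neither the carbamate nor the quaternary CMe2 carbon offers a hydrogen in the 1,5 position, and slow release of 7 from the cesium salt keeps carbene dimerisation and azine formation low.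

Step 6
Reactants: 8 (2R)-2-[2-(triethylsilyloxy)propan-2-yl]-2,3-dihydro-1-benzofuran-4-yl diethylcarbamate
Product: 10 (2R)-5-acetyl-2-[2-(triethylsilyloxy)propan-2-yl]-2,3-dihydro-1-benzofuran-4-yl diethylcarbamate, via C5 aryllithium 9 (not isolated)
Conditions: s-BuLi, TMEDA, THF, −78 °C; then MeC(O)N(OMe)Me, −78 °C; aq NH4Cl quench at −78 °C
Reagents that add atoms: N-methoxy-N-methylacetamide, CC(=O)N(C)OC
Why: Directed ortho-metalation (Snieckus): the O-carbamate is the strongest directing group and C5 is its only free ortho position (C3a is substituted), kinetic conditions at −78 °C avoid benzylic C3 deprotonation and the anionic ortho-Fries shift, and the Weinreb amide gives the methyl ketone through a chelated tetrahedral adduct, while C2 bears no acidic hydrogen and keeps its configuration.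

Step 7
Reactants: 11 4-hydroxybenzaldehyde; 12 3-chloro-3-methylbut-1-yne
Product: 13 4-[(2-methylbut-3-yn-2-yl)oxy]benzaldehyde
Conditions: K2CO3, KI (cat.), CuI (cat.), acetone, 60 °C
Reagents that add atoms: none
Why: Copper-assisted O-alkylation of the phenoxide with the tertiary propargylic chloride gives the aryl 1,1-dimethylpropargyl ether.

Step 8
Reactants: 13 4-[(2-methylbut-3-yn-2-yl)oxy]benzaldehyde
Product: 15 2,2-dimethyl-2H-chromene-6-carbaldehyde, via ortho-allenylphenol 14 (not isolated)
Conditions: N,N-diethylaniline, 190 °C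
Reagents that add atoms: none
Why: Aromatic propargyl Claisen rearrangement and enolisation give ortho-allenylphenol 14, whose 1,5-hydrogen shift to the ortho-quinone methide and oxa-6π electrocyclisation close the pyran ring; the two ortho positions are equivalent, so a single chromene should form.

Step 9
Reactants: 10 (2R)-5-acetyl-2-[2-(triethylsilyloxy)propan-2-yl]-2,3-dihydro-1-benzofuran-4-yl diethylcarbamate; 15 2,2-dimethyl-2H-chromene-6-carbaldehyde
Product: 17 (2R)-5-[(2E)-3-(2,2-dimethyl-2H-chromen-6-yl)prop-2-enoyl]-2-[2-(triethylsilyloxy)propan-2-yl]-2,3-dihydro-1-benzofuran-4-yl diethylcarbamate, via aldol adduct 16 (not isolated)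
Conditions: KOH (50% aq), EtOH, 0 °C to rt
Reagents that add atoms: none
Why: Claisen–Schmidt condensation, in which the methyl ketone enolate adds to the non-enolisable aldehyde and aldol 16 dehydrates (E1cB) to the conjugated (E)-enone, while at room temperature the N,N-diethylcarbamate resists hydroxide and the carbamoyl Baker–Venkataraman shift, which needs a preformed enolate at reflux.

Step 10
Reactants: 17 (2R)-5-[(2E)-3-(2,2-dimethyl-2H-chromen-6-yl)prop-2-enoyl]-2-[2-(triethylsilyloxy)propan-2-yl]-2,3-dihydro-1-benzofuran-4-yl diethylcarbamate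
Product: 18 (2E)-3-(2,2-dimethyl-2H-chromen-6-yl)-1-{(2R)-4-hydroxy-2-[2-(triethylsilyloxy)propan-2-yl]-2,3-dihydro-1-benzofuran-5-yl}prop-2-en-1-one
Conditions: KOH, EtOH/H2O, 50–60 °C; then aq citric acid, 0 °C
Reagents that add atoms: none
Why: Saponification of the aryl carbamate by addition–elimination at the carbamoyl carbon, eased by the ortho acyl group that makes the chelated phenoxide a good leaving group; the enone has no enolisable hydrogen, so no acyl migration can compete, and the phenoxide formed deactivates the enone towards conjugate addition.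

Step 11
Reactants: 18 (2E)-3-(2,2-dimethyl-2H-chromen-6-yl)-1-{(2R)-4-hydroxy-2-[2-(triethylsilyloxy)propan-2-yl]-2,3-dihydro-1-benzofuran-5-yl}prop-2-en-1-one
Product: 19 (2E)-3-(2,2-dimethyl-2H-chromen-6-yl)-1-[(2R)-4-hydroxy-2-(2-hydroxypropan-2-yl)-2,3-dihydro-1-benzofuran-5-yl]prop-2-en-1-one
Conditions: HF·pyridine, pyridine, THF, 0 °C to rt
Reagents that add atoms: none
Why: Fluoride-induced cleavage of the tertiary triethylsilyl ether under buffered conditions, which leave the hydroxychalcone, the chromene and the C2 stereocentre untouched.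

**Compound list**

1 | 2,6-dihydroxybenzaldehyde | O=Cc1c(O)cccc1O | starting material
2 | 2,2-dimethyloxirane | CC1(C)CO1 | starting material
3 | 2-hydroxy-6-(2-hydroxy-2-methylpropoxy)benzaldehyde | O=Cc1c(O)cccc1OCC(C)(C)O | intermediate
4 | 2-formyl-3-(2-hydroxy-2-methylpropoxy)phenyl diethylcarbamate | CCN(CC)C(=O)Oc1cccc(OCC(C)(C)O)c1C=O | intermediate
5 | 2-formyl-3-[2-methyl-2-(triethylsilyloxy)propoxy]phenyl diethylcarbamate | CCN(CC)C(=O)Oc1cccc(OCC(C)(C)O[Si](CC)(CC)CC)c1C=O | intermediate
6 | 2-[(E)-(2-tosylhydrazinylidene)methyl]-3-[2-methyl-2-(triethylsilyloxy)propoxy]phenyl diethylcarbamate | CCN(CC)C(=O)Oc1cccc(OCC(C)(C)O[Si](CC)(CC)CC)c1/C=N/NS(=O)(=O)c1ccc(C)cc1 | intermediate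
7 | 2-(diazomethyl)-3-[2-methyl-2-(triethylsilyloxy)propoxy]phenyl diethylcarbamate (formed in the flask) | CCN(CC)C(=O)Oc1cccc(OCC(C)(C)O[Si](CC)(CC)CC)c1C=[N+]=[N-] | intermediate
8 | (2R)-2-[2-(triethylsilyloxy)propan-2-yl]-2,3-dihydro-1-benzofuran-4-yl diethylcarbamate | CCN(CC)C(=O)Oc1cccc2c1C[C@H](C(C)(C)O[Si](CC)(CC)CC)O2 | intermediate
9 | (2R)-5-lithio-2-[2-(triethylsilyloxy)propan-2-yl]-2,3-dihydro-1-benzofuran-4-yl diethylcarbamate (formed in the flask) | CCN(CC)C(=O)Oc1c([Li])ccc2c1C[C@H](C(C)(C)O[Si](CC)(CC)CC)O2 | intermediate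
10 | (2R)-5-acetyl-2-[2-(triethylsilyloxy)propan-2-yl]-2,3-dihydro-1-benzofuran-4-yl diethylcarbamate | CCN(CC)C(=O)Oc1c(C(C)=O)ccc2c1C[C@H](C(C)(C)O[Si](CC)(CC)CC)O2 | intermediate
11 | 4-hydroxybenzaldehyde | O=Cc1ccc(O)cc1 | starting material
12 | 3-chloro-3-methylbut-1-yne | CC(C)(Cl)C#C | starting material
13 | 4-[(2-methylbut-3-yn-2-yl)oxy]benzaldehyde | CC(C)(C#C)Oc1ccc(C=O)cc1 | intermediate
14 | 4-hydroxy-3-(3-methylbuta-1,2-dien-1-yl)benzaldehyde (formed in the flask) | CC(C)=C=Cc1cc(C=O)ccc1O | intermediate
15 | 2,2-dimethyl-2H-chromene-6-carbaldehyde | CC1(C)C=Cc2cc(C=O)ccc2O1 | intermediate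
16 | (2R)-5-[3-(2,2-dimethyl-2H-chromen-6-yl)-3-hydroxypropanoyl]-2-[2-(triethylsilyloxy)propan-2-yl]-2,3-dihydro-1-benzofuran-4-yl diethylcarbamate (both carbinol epimers, formed in the flask) | CCN(CC)C(=O)Oc1c(C(=O)CC(O)c3ccc4OC(C)(C)C=Cc4c3)ccc2c1C[C@H](C(C)(C)O[Si](CC)(CC)CC)O2 | intermediate
17 | (2R)-5-[(2E)-3-(2,2-dimethyl-2H-chromen-6-yl)prop-2-enoyl]-2-[2-(triethylsilyloxy)propan-2-yl]-2,3-dihydro-1-benzofuran-4-yl diethylcarbamate | CCN(CC)C(=O)Oc1c(C(=O)/C=C/c3ccc4OC(C)(C)C=Cc4c3)ccc2c1C[C@H](C(C)(C)O[Si](CC)(CC)CC)O2 | intermediate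
18 | (2E)-3-(2,2-dimethyl-2H-chromen-6-yl)-1-{(2R)-4-hydroxy-2-[2-(triethylsilyloxy)propan-2-yl]-2,3-dihydro-1-benzofuran-5-yl}prop-2-en-1-one | Oc1c(C(=O)/C=C/c3ccc4OC(C)(C)C=Cc4c3)ccc2c1C[C@H](C(C)(C)O[Si](CC)(CC)CC)O2 | intermediate
19 | (2E)-3-(2,2-dimethyl-2H-chromen-6-yl)-1-[(2R)-4-hydroxy-2-(2-hydroxypropan-2-yl)-2,3-dihydro-1-benzofuran-5-yl]prop-2-en-1-one | CC1(C)C=Cc2cc(/C=C/C(=O)c3ccc4c(c3O)C[C@H](C(C)(C)O)O4)ccc2O1 | target

**Step count**

Total: 11 steps. Longest linear sequence: 9 steps (steps 1–6, then 9–11); steps 7 and 8 form the ring B branch.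

**Steps most likely to fail**

1. Step 5. Hydrogen abstraction from an ether methylene that is activated by oxygen only and shielded by the neighbouring quaternary carbon may be slow for a carbene radical flanked by two ortho substituents. Carbene dimerisation, azine formation or reduction could then take over, or the two enantiotopic hydrogens may be poorly distinguished. The fallback sets out from 1 and comes back at 8, building the ring by aldol-type annulation instead of C–H insertion. Compound 1 is condensed with ethyl bromoacetate (K2CO3, DMF, 100 °C; O-alkylation, intramolecular aldol condensation, dehydration) to ethyl 4-hydroxy-1-benzofuran-2-carboxylate F1. Carbamoylation (Et2NCOCl, K2CO3, MeCN) gives ethyl 4-[(diethylcarbamoyl)oxy]-1-benzofuran-2-carboxylate F2. Hydrogenation of the furan double bond (H2, Pd/C, AcOH) gives racemic ethyl 4-[(diethylcarbamoyl)oxy]-2,3-dihydro-1-benzofuran-2-carboxylate F3. The racemate is resolved by chromatography on a chiral stationary phase (or lipase-mediated kinetic resolution) to ethyl (2R)-4-[(diethylcarbamoyl)oxy]-2,3-dihydro-1-benzofuran-2-carboxylate F4. Double addition of MeMgBr (CeCl3, THF, −40 °C) gives (2R)-2-(2-hydroxypropan-2-yl)-2,3-dihydro-1-benzofuran-4-yl diethylcarbamate F5, and silylation (Et3SiOTf, 2,6-lutidine) returns to 8.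

2. Step 6. Proton transfer from the enolisable acetamide to the aryllithium may return 8. If the temperature rises, carbamoyl migration to C5 (anionic ortho-Fries) or deprotonation at benzylic C3 with opening of the dihydrofuran may intervene. The fallback sets out from 15 and 8 and comes back at 17, making the aryl–acyl bond with the whole enone in place and dropping the aldol step. Horner–Wadsworth–Emmons olefination of 15 with diethyl {2-[methoxy(methyl)amino]-2-oxoethyl}phosphonate (NaH, THF) gives the non-enolisable (2E)-3-(2,2-dimethyl-2H-chromen-6-yl)-N-methoxy-N-methylprop-2-enamide F6. Aryllithium 9, generated from 8 as in step 6, is acylated with it at −78 °C (1,2-addition, chelated adduct) to give 17 directly.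

3. Step 10. Hot alkali may add reversibly to the enone and fragment it by retro-aldol reaction. The liberated phenoxide may close onto the enone to a flavanone-type chromanone, or hydrolysis may stall. The fallback sets out from 10 and comes back at 18, removing the carbamate by reduction before the enone exists. LiAlH4 (THF, 0 °C to reflux) reduces the ketone and cleaves the aryl carbamate to (2R)-5-(1-hydroxyethyl)-2-[2-(triethylsilyloxy)propan-2-yl]-2,3-dihydro-1-benzofuran-4-ol F7. MnO2 (CH2Cl2, rt) reoxidises the benzylic alcohol to 1-{(2R)-4-hydroxy-2-[2-(triethylsilyloxy)propan-2-yl]-2,3-dihydro-1-benzofuran-5-yl}ethan-1-one F8. Claisen–Schmidt condensation of this hydroxy ketone with 15 (KOH, EtOH, rt) gives 18.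

**Further compounds**

F1 | step 5 | ethyl 4-hydroxy-1-benzofuran-2-carboxylate | CCOC(=O)c1cc2c(O)cccc2o1
F2 | step 5 | ethyl 4-[(diethylcarbamoyl)oxy]-1-benzofuran-2-carboxylate | CCOC(=O)c1cc2c(OC(=O)N(CC)CC)cccc2o1
F3 | step 5 | racemic ethyl 4-[(diethylcarbamoyl)oxy]-2,3-dihydro-1-benzofuran-2-carboxylate | CCOC(=O)C1Cc2c(OC(=O)N(CC)CC)cccc2O1
F4 | step 5 | ethyl (2R)-4-[(diethylcarbamoyl)oxy]-2,3-dihydro-1-benzofuran-2-carboxylate | CCOC(=O)[C@H]1Cc2c(OC(=O)N(CC)CC)cccc2O1
F5 | step 5 | (2R)-2-(2-hydroxypropan-2-yl)-2,3-dihydro-1-benzofuran-4-yl diethylcarbamate | CCN(CC)C(=O)Oc1cccc2c1C[C@H](C(C)(C)O)O2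
F6 | step 6 | (2E)-3-(2,2-dimethyl-2H-chromen-6-yl)-N-methoxy-N-methylprop-2-enamide | CON(C)C(=O)/C=C/c1ccc2OC(C)(C)C=Cc2c1
F7 | step 10 | (2R)-5-(1-hydroxyethyl)-2-[2-(triethylsilyloxy)propan-2-yl]-2,3-dihydro-1-benzofuran-4-ol (both carbinol epimers) | Oc1c(C(C)O)ccc2c1C[C@H](C(C)(C)O[Si](CC)(CC)CC)O2
F8 | step 10 | 1-{(2R)-4-hydroxy-2-[2-(triethylsilyloxy)propan-2-yl]-2,3-dihydro-1-benzofuran-5-yl}ethan-1-one | Oc1c(C(C)=O)ccc2c1C[C@H](C(C)(C)O[Si](CC)(CC)CC)O2
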